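**Retrosynthetic overview**
- Last event: the spiro γ-lactone is closed by forming the bond between the carboxyl oxygen and the benzylic cyclobutane carbon C3' (acid-catalysed hydrolactonisation of an aryl-cyclobutene acid), which also creates the C8' stereocentre. Enabling feature: C3'=C8' is a strained, tetrasubstituted styrene double bond inside the cis-fused cyclobutene, and the benzene ring on C3' carries CO2H in the ortho position, five atoms from C3'.
- The acid comes from the aryl bromide (Pd hydroxycarbonylation); the propyl group on C8' from Negishi coupling of a cyclobutenyl triflate; the triflate from an α-aryl cyclobutanone.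
- The cyclobutanone (bonds C6–C8' and C7–C3', cis ring fusion, absolute configuration) comes from an auxiliary-controlled keteniminium [2+2] cycloaddition of a C2-symmetric (2-bromophenyl)acetamide to the C6=C7 bond of (Z)-ligustilide.
- Ring order: butenolide and cyclohexadiene rings are bought in (Z)-ligustilide → cyclobutane → spiro-phthalide lactone.

Key step: step 6

Locants: the ligustilide half uses phthalide numbering (C1 lactone carbonyl, O2, C3, C3a, C4–C7, C7a, C8 = butylidene CH). C8' and C3' are the two cyclobutane carbons introduced in step 2; C8' is bonded to C6 and C3' to C7. The CIP labels at C6/C7 change between 12 and 13 only because priorities change; the geometry is the same.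

The sense of induction of the auxiliary is not assigned in advance; the two enantiomers of the amine are equally available, and the one that delivers the (6R,7S)-cycloadduct is used.

Step 1
Reactants: 1 2-(2-bromophenyl)acetic acid; 2 trans-2,5-dimethylpyrrolidine, as the enantiomer that leads to the 6R,7S series in step 2
Product: 4 2-(2-bromophenyl)-1-(trans-2,5-dimethylpyrrolidin-1-yl)ethan-1-one, via 2-(2-bromophenyl)acetyl chloride 3 (not isolated)
Conditions: (COCl)2, DMF (cat.), CH2Cl2, 0 → 23 °C; then 2, Et3N, CH2Cl2, 0 → 23 °C
Reagents that add atoms: oxalyl chloride, O=C(Cl)C(=O)Cl (Cl of 3 only)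
Why: Acid chloride formation followed by N-acylation of the hindered secondary amine should give the tertiary amide; no stereocentre is formed, and the C2 symmetry of the auxiliary means amide rotamers are equivalent.

Step 2
Reactants: 4 2-(2-bromophenyl)-1-(trans-2,5-dimethylpyrrolidin-1-yl)ethan-1-one (1.5 equiv); 5 (Z)-ligustilide
Product: 8 (6R,7S)-cyclobutanone [C8'(=O) on C6; C3'H(2-bromophenyl) on C7; both C3' epimers], via keteniminium triflate 6 (not isolated), via cyclobutaniminium triflate 7 (not isolated)
Conditions: Tf2O, 2,4,6-collidine, CH2Cl2, −20 → 23 °C; then aq. NaHCO3, 23 °C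
Reagents that add atoms: water, O; trifluoromethanesulfonic anhydride, O=S(=O)(OS(=O)(=O)C(F)(F)F)C(F)(F)F (triflate counter-ion of 6 and 7 only)
Why: Amide activation gives the keteniminium salt, whose [2+2] cycloaddition (keteniminium–olefin cycloaddition, with the ketene-type regiochemistry seen for cyclopentadiene and 1,3-cyclohexadiene) should occur at the terminal, least hindered C6=C7 bond, the electrophilic central carbon bonding to the diene terminus C6 and the aryl-bearing carbon to C7; suprafacial addition to the ring alkene enforces the cis fusion, the C2-symmetric pyrrolidinium shields one face of the keteniminium and so sets C6 and C7, the epimerisable C3' centre is left undefined, and bicarbonate hydrolysis releases ketone and auxiliary.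

Step 3
Reactants: 8 (6R,7S)-cyclobutanone
Product: 10 (6R,7S)-cyclobutenyl triflate [C8'–OTf; C3'=C8'; 2-bromophenyl on C3'], via sodium cyclobutenolate 9 (not isolated)
Conditions: NaHMDS (1.05 equiv), THF, −78 °C; then PhNTf2, −78 → 0 °C
Reagents that add atoms: N-phenylbis(trifluoromethanesulfonimide), O=S(=O)(N(c1ccccc1)S(=O)(=O)C(F)(F)F)C(F)(F)F; sodium bis(trimethylsilyl)amide, C[Si](C)(C)[N-][Si](C)(C)C.[Na+] (Na+ of 9 only)
Why: The benzylic C3'–H is by far the more acidic α-position (the other is the C6 bridgehead), so both C3' epimers of 8 should converge on one aryl-conjugated cyclobutenolate that PhNTf2 traps on oxygen (enol triflate formation), erasing C3' and placing the leaving group on C8'.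

Step 4
Reactants: 10 (6R,7S)-cyclobutenyl triflate
Product: 11 (6R,7S)-3'-(2-bromophenyl)-8'-propylcyclobutene
Conditions: n-PrZnBr (1.3 equiv), Pd(dppf)Cl2 (5 mol %), THF, 23 °C
Reagents that add atoms: n-propylzinc bromide, CCC[Zn]Br
Why: Negishi sp2–sp3 coupling: the alkenyl triflate should undergo oxidative addition much faster than the hindered ortho-substituted aryl bromide at room temperature, dppf favours reductive elimination over β-hydride elimination of the n-propyl–Pd species, the organozinc leaves the enol lactone untouched, and no stereocentre is formed.

Step 5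
Reactants: 11 (6R,7S)-3'-(2-bromophenyl)-8'-propylcyclobutene
Product: 12 2-[(6R,7S)-8'-propylcyclobuten-3'-yl]benzoic acid
Conditions: Pd(OAc)2 (5 mol %), Xantphos, CO (1 atm), H2O, Et3N, 1,4-dioxane, 80 °C; dilute citric acid work-up
Reagents that add atoms: carbon monoxide, [C-]#[O+]; water, O
Why: Palladium-catalysed hydroxycarbonylation of the aryl bromide (oxidative addition, CO insertion, capture of the acyl–Pd by water); the tetrasubstituted cyclobutene is a poor partner for migratory insertion, any enol lactone opened by the aqueous amine is a keto acid that should reclose to the (Z)-butylidene lactone under the acid of step 6, and no stereocentre is touched.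

Step 6
Reactants: 12 2-[(6R,7S)-8'-propylcyclobuten-3'-yl]benzoic acid
Product: 13 (3'R,6S,7R,8'R)-spiro-phthalide target
Conditions: TfOH (10 mol %), CH2Cl2 (anhydrous), 0 → 23 °C
Reagents that add atoms: none
Why: The acid protonates the strained, tetrasubstituted styrene double bond C3'=C8' at C8' (Markovnikov) to give the tertiary benzylic cyclobutyl cation at C3', which the ortho-carboxyl oxygen captures to form the O–C3' bond; the closest known reaction type is the Brønsted-acid-catalysed intramolecular hydroacyloxylation of 2-(1-alkenyl)benzoic acids to 3,3-disubstituted phthalides. The γ-lactone closes in a 5-exo-trig mode (C3' inside the new ring, C8' outside), creating the spiro centre. C8' is set by protonation on the convex exo face of the cis-bicyclo[4.2.0]octene (the face of H-6 and H-7), which leaves the propyl group endo; C3' is set by C–O bond formation on the endo face, anti to the new C8'–H, which puts the benzo ring on the open exo face where its peri C–H meets only H-7 and H-8'. Because the benzylic C–O bond can re-ionise under the conditions, a kinetic C3' epimer (or, through the cyclobutene, a C8' epimer) should be funnelled to this least congested diastereomer. The step needs Markovnikov regioselectivity, secured by benzylic stabilisation and the five- rather than six-membered lactone, and chemoselectivity over the butylidene enol lactone, secured by the ring strain of the cyclobutene, the intramolecular nucleophile and a catalytic amount of acid under anhydrous conditions.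

**Compound list**
1 | 2-(2-bromophenyl)acetic acid | OC(=O)Cc1ccccc1Br | starting material
2 | 2,5-dimethylpyrrolidine (trans, C2-symmetric; one enantiomer, its hand not drawn here or in 4, 6 and 7) | CC1CCC(C)N1 | starting material
3 | 2-(2-bromophenyl)acetyl chloride | ClC(=O)Cc1ccccc1Br | intermediate
4 | 2-(2-bromophenyl)-1-(trans-2,5-dimethylpyrrolidin-1-yl)ethan-1-one | CC1CCC(C)N1C(=O)Cc1ccccc1Br | intermediate
5 | (Z)-ligustilide, (3Z)-3-butylidene-4,5-dihydro-2-benzofuran-1(3H)-one | CCC/C=C1\OC(=O)C2=C1CCC=C2 | starting material
6 | trans-1-[2-(2-bromophenyl)ethenylidene]-2,5-dimethylpyrrolidin-1-ium triflate (keteniminium salt) | CC1CCC(C)[N+]1=C=Cc1ccccc1Br.[O-]S(=O)(=O)C(F)(F)F | intermediate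
7 | (6R,7S)-cyclobutaniminium triflate: cis-fused four-membered ring on C6–C7 of the ligustilide skeleton, iminium carbon C8' on C6, C3'H(2-bromophenyl) on C7, C3' epimers | CCC/C=C1\OC(=O)C2=C1CC[C@H]1C(=[N+]3C(C)CCC3C)C(c3ccccc3Br)[C@@H]21.[O-]S(=O)(=O)C(F)(F)F | intermediate
8 | (6R,7S)-cyclobutanone: cis-fused, C8'(=O) on C6, C3'H(2-bromophenyl) on C7, (Z)-butylidene butenolide intact, both C3' epimers | CCC/C=C1\OC(=O)C2=C1CC[C@H]1C(=O)C(c3ccccc3Br)[C@@H]21 | intermediate
9 | sodium (6R,7S)-cyclobutenolate of 8 (O− on C8', C3'=C8') | CCC/C=C1\OC(=O)C2=C1CC[C@H]1C([O-])=C(c3ccccc3Br)[C@@H]21.[Na+] | intermediate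
10 | (6R,7S)-cyclobutenyl triflate (OTf on C8', C3'=C8', 2-bromophenyl on C3') | CCC/C=C1\OC(=O)C2=C1CC[C@H]1C(OS(=O)(=O)C(F)(F)F)=C(c3ccccc3Br)[C@@H]21 | intermediate
11 | (6R,7S)-3'-(2-bromophenyl)-8'-propylcyclobutene, cis-fused to C6–C7 | CCC/C=C1\OC(=O)C2=C1CC[C@H]1C(CCC)=C(c3ccccc3Br)[C@@H]21 | intermediate
12 | 2-[(6R,7S)-8'-propylcyclobuten-3'-yl]benzoic acid (as 11 with CO2H in place of Br) | CCC/C=C1\OC(=O)C2=C1CC[C@H]1C(CCC)=C(c3ccccc3C(=O)O)[C@@H]21 | intermediate
13 | (3'R,6S,7R,8'R)-spiro-phthalide; cyclobutane cis-fused at C6–C7, propyl on C8' cis to C5, lactone oxygen on C3' cis to propyl and C7a, benzo ring on the face of H-6/H-7/H-8' | CCC/C=C1\OC(=O)C2=C1CC[C@H]1[C@@H](CCC)[C@@]3(OC(=O)c4ccccc43)[C@@H]21 | target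

**Totals**
Total step count: 6. Longest linear sequence: 6 (steps 1–6 from 1; five steps from 5).

**Steps most likely to fail**

Step 2. What may go wrong: the auxiliary may discriminate poorly between the two faces of the flat diene, or the strongly electrophilic keteniminium may attack the exocyclic enol-lactone double bond (C3=C8) instead of C6=C7. Fallback: set out from 3 and 5. Dehydrochlorination of 3 with i-Pr2NEt gives (2-bromophenyl)ketene F1, a neutral and milder partner whose thermal ketene–diene [2+2] cycloaddition to the diene terminus of 5 should give 8 as the racemate, that is, together with the enantiomer of 8 F2. Preparative chromatography on a chiral stationary phase removes F2, and the route is rejoined at 8.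

Step 5. What may go wrong: oxidative addition at the hindered ortho-substituted bromide may be slow, leaving the enol lactone exposed to warm aqueous amine (ring opening), or the acyl–palladium may insert into the neighbouring cyclobutene. Fallback: set out from 11. Bromine–lithium exchange (t-BuLi, THF/Et2O/pentane, −100 °C) gives the aryllithium F3, which is quenched at once with CO2; acidic work-up returns to 12.

Step 6. What may go wrong: the acid may hydrate or isomerise the butylidene enol lactone, or the cyclobutyl cation may rearrange before the carboxyl group captures it. Fallback: set out from 12 and go directly to 13 under neutral radical–polar crossover conditions. Cobalt-salen-catalysed hydrogen-atom transfer (silane, N-fluoro-2,4,6-trimethylpyridinium oxidant) delivers H• to C8' on the exo face; the benzylic C3' radical is oxidised and captured by the carboxyl group (Markovnikov hydroacyloxylation). No new compound is made (F0).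

**Further compounds**
F1 | step 2 | (2-bromophenyl)ketene | O=C=Cc1ccccc1Br
F2 | step 2 | enantiomer of 8, (6S,7R)-cyclobutanone | CCC/C=C1\OC(=O)C2=C1CC[C@@H]1C(=O)C(c3ccccc3Br)[C@H]21
F3 | step 5 | aryllithium derived from 11 (Li in place of Br) | CCC/C=C1\OC(=O)C2=C1CC[C@H]1C(CCC)=C(c3ccccc3[Li])[C@@H]21
F0 | step 6 | none | none
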